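**Retrosynthetic overview** (locants: bicyclo[3.1.1]heptane unit with spiro carbon C2, bridgeheads C1 and C5, ring CH2 groups C3 and C4, CMe2 = C6, CH2 bridge = C7; primed locants = chromene part)

1. Target 18 ⇐ bridgehead acid 17 by radical hydrodecarboxylation at C5, which removes the activating group of the key step.
2. 17 ⇐ exo-methylene acid 13 + syncarpic acid 14 + isobutyraldehyde 15: Knoevenagel condensation, then inverse-electron-demand oxa-Diels–Alder reaction; the pyran ring is formed last (O–C2 and CH2–C4' bonds).
3. 13 ⇐ ester 11 ⇐ (3+3) annulation of bicyclo[1.1.0]butane ester 5 with 2-bromo-4-chlorobut-1-ene 7: strain-release addition makes C1–C2, then the enolate so formed closes the six-membered ring by making the C4–C5 bond.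
4. Enabling feature: the four-membered ring C1–C6–C5–C7. Its 1,3-related bridgeheads C1 and C5 are the two ends of the central bond of a bicyclobutane, and C5 is a CH that can carry a temporary ester and so become the enolate carbon.
5. 5 ⇐ prenylated diazo ester 4 by asymmetric intramolecular cyclopropanation (sets both bridgeheads). Ring order: bicyclobutane → six-membered carbocycle of the bicyclo[3.1.1]heptane → pyran; the trione ring comes from 14.

Key step: step 5

Assumption (remark on the chemistry): the sense of induction of Rh2(S-NTTL)4 (NTTL = N-1,8-naphthaloyl-tert-leucinate) with the prenyl substrate 4 cannot be predicted with certainty; the catalyst enantiomer that gives (1S,3R)-5 is used and is written here as the (S)-catalyst.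

**Route**

Step 1
Reactants: 1 tert-butyl acetoacetate; 2 1-bromo-3-methylbut-2-ene (prenyl bromide)
Product: 3 tert-butyl 2-acetyl-5-methylhex-4-enoate (racemic)
Conditions: NaH, THF, 0 °C → rt
Reagents that add atoms: none
Why: Acetoacetic ester alkylation: the sodium enolate of the β-keto ester is C-alkylated by the allylic bromide, and the stereocentre formed is destroyed in step 2.

Step 2
Reactants: 3 tert-butyl 2-acetyl-5-methylhex-4-enoate
Product: 4 tert-butyl 2-diazo-5-methylhex-4-enoate
Conditions: p-ABSA, DBU, MeCN, 0 °C → rt
Reagents that add atoms: 4-acetamidobenzenesulfonyl azide (p-ABSA), CC(=O)Nc1ccc(cc1)S(=O)(=O)N=[N+]=[N-]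
Why: Regitz deacylative diazo transfer: the enolate attacks the sulfonyl azide and the acetyl group leaves as the N-acetylsulfonamide, which gives the α-alkyl-α-diazo ester.

Step 3
Reactants: 4 tert-butyl 2-diazo-5-methylhex-4-enoate
Product: 5 tert-butyl (1S,3R)-2,2-dimethylbicyclo[1.1.0]butane-1-carboxylate
Conditions: Rh2(S-NTTL)4 (1 mol %), toluene, −78 °C, slow addition of 4; solution used directly
Reagents that add atoms: none
Why: Enantioselective intramolecular cyclopropanation (bicyclobutanation of a 2-diazopent-4-enoate) by the divalent rhodium carbene, in which the chiral carboxylate ligands select the alkene face and so set both bridgehead centres together, while low temperature and the bulky ligand should hold back the 1,2-hydride shift.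

Step 4
Reactants: 6 3-bromobut-3-en-1-ol
Product: 7 2-bromo-4-chlorobut-1-ene
Conditions: PPh3, N-chlorosuccinimide, CH2Cl2, 0 °C → rt
Reagents that add atoms: N-chlorosuccinimide, ClN1C(=O)CCC1=O
Why: Appel-type chlorination of the primary alcohol (alkoxyphosphonium activation, SN2 by chloride), to which the vinyl bromide is inert.

Step 5
Reactants: 5 tert-butyl (1S,3R)-2,2-dimethylbicyclo[1.1.0]butane-1-carboxylate; 7 2-bromo-4-chlorobut-1-ene
Product: 11 tert-butyl (1S,5R)-6,6-dimethyl-4-methylidenebicyclo[3.1.1]heptane-1-carboxylate, via (4-chlorobut-1-en-2-yl)lithium 8 (not isolated), via (4-chlorobut-1-en-2-yl)magnesium bromide 9 (not isolated), via bromomagnesium ester enolate 10 (not isolated)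
Conditions: 7, t-BuLi (2 equiv), Et2O, −78 °C; MgBr2·OEt2; then 5, CuBr·SMe2 (10 mol %), PBu3 (20 mol %), THF, −78 → 0 °C; then DMPU, 0 → 40 °C
Reagents that add atoms: tert-butyllithium, [Li]C(C)(C)C (lithium in 8 only); magnesium bromide, Br[Mg]Br (magnesium and bromine in 9 and 10 only); none of their atoms remains in 11
Why: Proposed new method: the vinyl Grignard 9, as its organocopper species (monovalent copper), should attack the σ* lobe of the central bond of 5 at the unsubstituted bridgehead (homoconjugate addition with inversion, as in cuprate openings of activated cyclopropanes), and the ester enolate 10 so released then displaces the primary chloride in a 6-exo-tet SN2 closure, which forms the C4–C5 bond and bridges the cyclobutane across its 1,3-positions. The closest known reactions are the copper-catalysed homoconjugate addition of Grignard reagents to bicyclobutane esters with intermolecular trapping of the enolate, and the methylenecyclopentane annulation in which the same 4-chloro-2-metallobut-1-ene adds to an enone and the enolate then closes onto the chloride; new is that both events take place on a bicyclobutane and give a bridged six-membered ring. The strain released on opening the bicyclobutane (about 40 kcal/mol) drives the first bond and leaves ample driving force for the modest extra strain of the bicyclo[3.1.1]heptane. The only stereocentre carried through is the attacked bridgehead, whose configuration comes from 5 with inversion; the ester-bearing carbon is planar in 10 and can bond only on the face that holds the chain, so both bridgeheads of 11 follow from 5. The step needs attack at the ring carbon and not at the ester carbonyl (tert-butyl ester, copper catalysis), C- and not O-alkylation (O-alkylation would give an eight-membered bridged ketene acetal), and substitution and not elimination (primary chloride, DMPU).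

Step 6
Reactants: 11 tert-butyl (1S,5R)-6,6-dimethyl-4-methylidenebicyclo[3.1.1]heptane-1-carboxylate
Product: 13 (1S,5R)-6,6-dimethyl-4-methylidenebicyclo[3.1.1]heptane-1-carboxylic acid, via trimethylsilyl ester 12 (not isolated)
Conditions: TMSOTf, 2,6-lutidine, CH2Cl2, 0 °C → rt; then pH 5 aqueous buffer
Reagents that add atoms: trimethylsilyl trifluoromethanesulfonate, C[Si](C)(C)OS(=O)(=O)C(F)(F)F (silicon in 12 only, lost on work-up)
Why: Silyl triflate dealkylation of the tert-butyl ester (loss of 2-methylpropene) under lutidine buffering and hydrolysis of the silyl ester on work-up, which avoids the protic acid that would isomerise the exocyclic alkene or open the four-membered ring, and touches no stereocentre.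

Step 7
Reactants: 13 (1S,5R)-6,6-dimethyl-4-methylidenebicyclo[3.1.1]heptane-1-carboxylic acid; 14 syncarpic acid (2,2,4,4-tetramethylcyclohexane-1,3,5-trione); 15 isobutyraldehyde
Product: 17 (1S,2S,5S,4'R)-6,6,6',6',8',8'-hexamethyl-5',7'-dioxo-4'-(propan-2-yl)-3',4',5',6',7',8'-hexahydrospiro[bicyclo[3.1.1]heptane-2,2'-chromene]-5-carboxylic acid, via 2,2,4,4-tetramethyl-6-(2-methylpropylidene)cyclohexane-1,3,5-trione 16 (not isolated)
Conditions: ethylenediammonium diacetate (10 mol %), 4 Å molecular sieves, toluene, 80 °C
Reagents that add atoms: none
Why: Knoevenagel condensation gives the 1-oxadiene 16, which should add to the exocyclic alkene of 13 in an inverse-electron-demand hetero-Diels–Alder reaction with the terminal CH2 bonding to the isobutylidene carbon and the carbonyl oxygen to C2 on the face away from the gem-dimethyl bridge (as β-pinene itself reacts), which sets the spiro centre, while C4' follows from the endo/exo orientation, so that 17 (cyclobutane bridgehead under the oxadiene, isopropyl cis to C1 across the pyran ring) is expected together with its C4' epimer and is separated by chromatography or crystallisation of the acids.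

Step 8
Reactants: 17 the spiro acid of step 7
Product: 18 (1S,2S,5R,4'R)-6,6,6',6',8',8'-hexamethyl-4'-(propan-2-yl)-3',4'-dihydrospiro[bicyclo[3.1.1]heptane-2,2'-chromene]-5',7'(6'H,8'H)-dione (target)
Conditions: 9-mesityl-10-phenylacridinium tetrafluoroborate (5 mol %), PhSSPh (10 mol %), i-Pr2NEt (20 mol %), 2,2,2-trifluoroethanol, 450 nm LEDs, rt
Reagents that add atoms: none
Why: Photoredox hydrodecarboxylation: the carboxylate is oxidised by the excited acridinium, loss of CO2 gives the bridgehead radical, and hydrogen-atom transfer from thiophenol (formed from the disulfide) makes the C5–H bond with the configuration fixed by the bicycle, no other stereocentre being touched.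

**Compound list**

1 | tert-butyl acetoacetate | CC(=O)CC(=O)OC(C)(C)C | starting material
2 | 1-bromo-3-methylbut-2-ene | CC(C)=CCBr | starting material
3 | tert-butyl 2-acetyl-5-methylhex-4-enoate (racemic) | CC(=O)C(CC=C(C)C)C(=O)OC(C)(C)C | intermediate
4 | tert-butyl 2-diazo-5-methylhex-4-enoate | CC(C)=CCC(=[N+]=[N-])C(=O)OC(C)(C)C | intermediate
5 | tert-butyl (1S,3R)-2,2-dimethylbicyclo[1.1.0]butane-1-carboxylate | CC(C)(C)OC(=O)[C@@]12C[C@@H]1C2(C)C | intermediate
6 | 3-bromobut-3-en-1-ol | C=C(Br)CCO | starting material
7 | 2-bromo-4-chlorobut-1-ene | C=C(Br)CCCl | intermediate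
8 | (4-chlorobut-1-en-2-yl)lithium | [Li]C(=C)CCCl | intermediate
9 | (4-chlorobut-1-en-2-yl)magnesium bromide | C=C([Mg]Br)CCCl | intermediate
10 | bromomagnesium enolate of tert-butyl (3R)-3-(4-chlorobut-1-en-2-yl)-2,2-dimethylcyclobutane-1-carboxylate | CC(C)(C)OC(O[Mg]Br)=C1C[C@H](C(=C)CCCl)C1(C)C | intermediate
11 | tert-butyl (1S,5R)-6,6-dimethyl-4-methylidenebicyclo[3.1.1]heptane-1-carboxylate | C=C1CC[C@]2(C(=O)OC(C)(C)C)C[C@H]1C2(C)C | intermediate
12 | trimethylsilyl (1S,5R)-6,6-dimethyl-4-methylidenebicyclo[3.1.1]heptane-1-carboxylate | C=C1CC[C@]2(C(=O)O[Si](C)(C)C)C[C@H]1C2(C)C | intermediate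
13 | (1S,5R)-6,6-dimethyl-4-methylidenebicyclo[3.1.1]heptane-1-carboxylic acid | C=C1CC[C@]2(C(=O)O)C[C@H]1C2(C)C | intermediate
14 | syncarpic acid (2,2,4,4-tetramethylcyclohexane-1,3,5-trione) | CC1(C)C(=O)CC(=O)C(C)(C)C1=O | starting material
15 | isobutyraldehyde | CC(C)C=O | starting material
16 | 2,2,4,4-tetramethyl-6-(2-methylpropylidene)cyclohexane-1,3,5-trione | CC(C)C=C1C(=O)C(C)(C)C(=O)C(C)(C)C1=O | intermediate
17 | (1S,2S,5S,4'R)-spiro acid (target skeleton with CO2H on bridgehead C5) | CC(C)[C@H]1C[C@]2(CC[C@]3(C(=O)O)C[C@H]2C3(C)C)OC2=C1C(=O)C(C)(C)C(=O)C2(C)C | intermediate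
18 | (1S,2S,5R,4'R)-6,6,6',6',8',8'-hexamethyl-4'-(propan-2-yl)-3',4'-dihydrospiro[bicyclo[3.1.1]heptane-2,2'-chromene]-5',7'(6'H,8'H)-dione | CC(C)[C@H]1C[C@]2(CC[C@@H]3C[C@H]2C3(C)C)OC2=C1C(=O)C(C)(C)C(=O)C2(C)C | target

**Step count and risks**

Total step count: 8. Longest linear sequence: 7 steps (1, 2, 3, 5, 6, 7, 8); step 4 is a one-step side branch.

Steps most likely to fail:

1. Step 5 (proposed new method). The enolate 10 may be protonated or act as a base (loss of HCl from the homoallylic chloride to a 2-substituted butadiene) faster than it closes the strained ring, and the chloro Grignard 9 may close on itself before it adds. The fallback sets out from 5 and 7 and comes back at 11, with the two bond formations decoupled. The copper-catalysed homoconjugate addition of 9 to 5 is stopped by an NH4Cl quench at low temperature, which should give the isolable tert-butyl (3R)-3-(4-chlorobut-1-en-2-yl)-2,2-dimethylcyclobutane-1-carboxylate F1 (both epimers at the ester-bearing carbon, which is re-enolised later). Finkelstein exchange (NaI, acetone) gives tert-butyl (3R)-3-(4-iodobut-1-en-2-yl)-2,2-dimethylcyclobutane-1-carboxylate F2. Slow addition of F2 to KN(SiMe3)2 in THF/DMPU at −78 → 0 °C under high dilution forms the potassium enolate of the iodo ester F3, which closes the same C4–C5 bond by intramolecular ester-enolate alkylation and gives 11.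

2. Step 3. Enantioselectivity may be eroded, and a 1,2-hydride shift of the carbene to the dienoate may compete, since the prenyl substrate lies outside the aryl-substituted cases on which the bicyclobutanation is established. The fallback sets out from 13 of insufficient enantiomeric purity and comes back at 13, with the absolute configuration no longer left to the catalyst. The acid is crystallised with 1-phenylethylamine (the enantiomer that gives the less soluble salt with 13, chosen by trial); the salt of the wanted acid, 1-phenylethylammonium (1S,5R)-6,6-dimethyl-4-methylidenebicyclo[3.1.1]heptane-1-carboxylate F4, is collected, while the diastereomeric 1-phenylethylammonium (1R,5S)-6,6-dimethyl-4-methylidenebicyclo[3.1.1]heptane-1-carboxylate F5 stays in the mother liquor. Aqueous citric acid liberates 13.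

3. Step 7. Endo/exo discrimination at C4' may be poor, and an ene reaction of the exocyclic alkene may compete, because substrate control by the remote bicycle is weak. The fallback sets out from 13 and separately prepared 16 and comes back at 17, with substrate control replaced by catalyst control. Heterodiene 16 is made from 14 and 15 at room temperature (proline, CH2Cl2), filtered and added at −40 °C to 13 and a chiral BINOL-derived N-triflylphosphoramide (10 mol %), which activates the oxadiene by hydrogen bonding as in cycloadditions of ortho-quinone methides with unactivated alkenes. Both catalyst enantiomers are screened and the matched one is used; this fallback makes no new compound (F0).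

Further compounds
F1 | step 5 | tert-butyl (3R)-3-(4-chlorobut-1-en-2-yl)-2,2-dimethylcyclobutane-1-carboxylate | CC(C)(C)OC(=O)C1C[C@H](C(=C)CCCl)C1(C)C
F2 | step 5 | tert-butyl (3R)-3-(4-iodobut-1-en-2-yl)-2,2-dimethylcyclobutane-1-carboxylate | CC(C)(C)OC(=O)C1C[C@H](C(=C)CCI)C1(C)C
F3 | step 5 | potassium enolate of the iodo ester | CC(C)(C)OC(O[K])=C1C[C@H](C(=C)CCI)C1(C)C
F4 | step 3 | 1-phenylethylammonium (1S,5R)-6,6-dimethyl-4-methylidenebicyclo[3.1.1]heptane-1-carboxylate (configuration of the amine, the same in F4 and F5, not encoded in the SMILES) | C=C1CC[C@]2(C(=O)[O-])C[C@H]1C2(C)C.CC([NH3+])c1ccccc1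
F5 | step 3 | 1-phenylethylammonium (1R,5S)-6,6-dimethyl-4-methylidenebicyclo[3.1.1]heptane-1-carboxylate | C=C1CC[C@@]2(C(=O)[O-])C[C@@H]1C2(C)C.CC([NH3+])c1ccccc1
F0 | step 7 | none | none
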